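Counted in millimolar, target plus isomer of the product hardly follows the charge in the closed flask. At the last readings the north run holds 1.50 mM, the north-east run 1.44 mM and the west run 1.68 mM, from 20 mM, 13 mM and 30 mM of substrate, and north still shows 92.2% of its substrate.

the same everywhere: enzyme 10 µM

|  | substrate | remark | time |
|---|---|---|---|
| north | 20 mM | run made earlier |  |
| north-east | 13 mM | run made earlier |  |
| west | 30 mM | run made earlier |  |
| dusk | 20 mM | a single well-mixed tank run continuously and read at steady state, 5.0 min in it on average |  |
| spring | 20 mM (fed, over 4.00 min) | a stirred flask in which substrate is dosed at a steady rate over 4.00 min without added volume, worked up at 5.0 min | 5.0 min |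
| noon | 20 mM | a closed flask charged with all of it at once and left for 5.0 min | 5.0 min |

- north (time / min: target / %, isomer of the product / %, substrate / %): 0.250: 2.9, 0, 97.3; 0.833: 5.9, 0, 95.6; 1.33: 5.9, 1.3, 93.2; 2.00: 6.7, 0.3, 92.3; 3.00: 6.7, 0.9, 92.2; 4.00: 6.4, 1.6, 92.2; 5.00: 6.3, 1.2, 92.2
- north-east (time / min: target / %, isomer of the product / %, substrate / %): 0.200: 3.9, 0.5, 97.1; 0.667: 8.1, 0.4, 92.4; 1.00: 8.5, 0.6, 90.9; 1.50: 10.1, 0.2, 89.6; 2.50: 9.8, 1.9, 89.3; 3.00: 10.1, 1.2, 89.2; 4.00: 9.1, 2.0, 89.5
- west (time / min: target / %, isomer of the product / %, substrate / %): 0.333: 3.0, 0, 97.1; 0.500: 3.0, 0.3, 97.3; 0.667: 3.1, 0.4, 96.2; 1.00: 4.1, 0, 96.5; 1.50: 4.3, 0, 95.2; 2.50: 4.5, 0.9, 94.7; 4.00: 4.6, 1.0, 94.3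

(scatter of a reading: 0.5 percentage points)

- the stated concentrations are those of everything mixed, before any reaction; amounts are the same in each set-up
- the feed brings no volume worth counting
- the earlier runs were made in a closed, stirred flask

- the set-up with the highest share of target in all that became target or isomer of the product, at the outlet or at the end ("none" if the first two lie within 2 percentage points) (dusk / spring / noon / none)
- share of target in all that became target or isomer of the product, at the outlet or at the end, dusk
- share of target in all that became target or isomer of the product, at the outlet or at the end, spring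
- share of target in all that became target or isomer of the product, at the outlet or at the end, noon

The north curve can be drawn from that level. Target starts on a slope r of 2.32 mM min⁻¹, read at the first point, and this tangent meets the level at a knee, t_k = 0.647 min. Taking the approach as exponential, t_h = 0.448 min is the time at which half of the product stands. The north readings of target still rise past the knee, to 6.7% at 2.00 min; from there substrate reads near 92.2% while target sags to 6.3% at 5.00 min, with isomer at 1.2%. The last 3 north readings, at a mean of 4.00 min, put 16.0% of the product in isomer. Reckoned as first-order loss counted from t_h, this gives the ageing constant k = 0.0491 min⁻¹, the rate at which target turns to isomer, a reading whose values each scatter by 0.5 percentage points. Its time scale, 20.4 min, is far longer than t_k, so the making counts as instantaneous and the share of target s follows the age of the product: s = exp(−k·age).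

Noon has age 4.55 min, so s = 80.0%. Dusk keeps target 5.0 min on average, so s = 1/(1 + kτ) = 80.3%. Spring has delivered 3.23 mM by the knee, more than north's level of 1.50 mM, so this reckoning lets its target age roughly as noon's does and puts its share near 80.0%. This reckoning therefore puts the set-ups within 2 points. The forecast gave 79% for dusk, 82% for spring and 81% for noon, verdict none, holding of spring: “Product therefore forms almost as in batch”.

The flask gives 82.8% in dusk, 82.6% in spring and 81.7% in noon, so the answer is none.

    substrate + enzyme → target + enzyme, rate k1*[substrate]*[enzyme]/(1 + ([substrate]/Km1) + ([target]/Kp1)) (1.70 mM, 14.0 mM, k = 3000 M⁻¹ s⁻¹)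
    enzyme ⇌ dormant form (K = 0.710, k = 0.00150 s⁻¹)
    enzyme → spent catalyst (k = 0.0300 s⁻¹)
    target ⇌ isomer of the product (K = 1.10, k = 8.50 × 10⁻⁴ s⁻¹)

In noon at 5.00 min, spent catalyst stands at 97.0% of the catalyst charged, with 92% of the substrate left. Noon read at 8.0 min has age 7.55 min, so k gives s = 69.0%, while that flask shows 73.3%, higher by 4.3 points.

(The readings are simulated with made-up constants; noise was put on by code.)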